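**Retrosynthetic overview**
1. 8 ⇒ 7: the C2–Br comes from the lactam C=O (POBr3), which also aromatises the five-membered ring.
2. 7 ⇒ 6: C3–C3a bond. The amide α-carbon, normally an enolate nucleophile, is used as an α-cation (bromo-enolonium equivalent) toward the ortho C–H of the N-aryl ring. The C3 bromine is carried in on that same carbon.
3. 6 ⇒ 3 + 4 (amide bond); 3 ⇒ 1 (N-methyl).
4. Ring order: the benzene ring is bought with both aryl bromines in place (meta/meta, so the two ortho sites are identical). The pyrrole ring is closed once, in step 3.
5. 8 has no stereocentre; C3 of 7 is a transient racemic centre.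

Assumption: 8 is achiral, so "single enantiomer" means only the constitution drawn; compound numbers follow the forward route.

**Step 1**
Reactants: 1 3,5-dibromoaniline
Product: 3 3,5-dibromo-N-methylaniline, via N-(methoxymethyl)-3,5-dibromoaniline 2 (not isolated)
Conditions: (CH2O)n (1.5 equiv), NaOMe (5 equiv), MeOH, rt, 16 h; then NaBH4 (1.5 equiv), reflux, 1 h
Reagents that add atoms: paraformaldehyde, as formaldehyde C=O (the OMe of 2 comes from the solvent methanol, CO, and is lost again)
Why: Reductive N-monomethylation: under NaOMe the aniline condenses once with formaldehyde to the hemiaminal ether 2, which NaBH4 reduces through the N-aryl iminium ion to the N-methylaniline, so dimethylation is avoided and the aryl bromides are untouched.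

**Step 2**
Reactants: 3 3,5-dibromo-N-methylaniline; 4 dibromoacetic acid
Product: 6 2,2-dibromo-N-(3,5-dibromophenyl)-N-methylacetamide, via dibromoacetic anhydride 5 (not isolated)
Conditions: 4 (2.2 equiv), DIC (1.1 equiv), CH2Cl2, 0 °C, 20 min; then 3, 0 °C → rt, 12 h
Reagents that add atoms: none
Why: Carbodiimide-mediated N-acylation: DIC converts two equivalents of 4 into the strongly electrophilic symmetrical anhydride 5, which acylates even this weakly nucleophilic N-methylaniline, and the halide-free activation rules out Br/Cl scrambling at the CHBr2 carbon.

**Step 3**
Reactants: 6 2,2-dibromo-N-(3,5-dibromophenyl)-N-methylacetamide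
Product: 7 (±)-3,4,6-tribromo-1-methylindolin-2-one
Conditions: AlBr3 (3 equiv), neat melt, 110–120 °C, N2 sweep, 1–2 h; then ice-water
Reagents that add atoms: none
Why: Proposed new method: a Stollé-type intramolecular Friedel–Crafts alkylation in which AlBr3 binds the amide oxygen and abstracts one bromide from the CHBr2 group, so that the amide α-carbon reacts as a bromine-stabilised α-carbamoyl cation with the ortho carbon of the N-aryl ring (two carbons that are both normally nucleophilic), the ring being held next to that carbon by the cis preference of N-methylanilides; the two ortho positions are equivalent so only the 4,6-dibromo isomer can form, the second bromine stays on C3, and the new C3 centre is racemic and is erased in step 4; the closest known reactions are the Stollé oxindole synthesis from α-haloacetanilides with AlCl3 and the Lewis-acid cyclisation of α-chloro-α-(methylthio)acetanilides to 3-(methylthio)oxindoles.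

**Step 4**
Reactants: 7 (±)-3,4,6-tribromo-1-methylindolin-2-one
Product: 8 2,3,4,6-tetrabromo-1-methyl-1H-indole
Conditions: POBr3 (3 equiv), 1,2-dichloroethane, reflux, 4–8 h; then ice-water
Reagents that add atoms: phosphorus oxybromide, O=P(Br)(Br)Br
Why: Vilsmeier-type deoxybromination of an N-alkyl oxindole: O-phosphorylation of the lactam gives a 3H-indolium ion, bromide adds at C2 and expels the phosphate, and loss of the acidic C3–H aromatises to the 2,3-dibromoindole; this is the known POBr3 conversion of oxindoles to 2-bromoindoles applied to a 3-bromo substrate, run without imidazole or any other nucleophilic base that could displace the C3 bromide.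

**Compound list**
1 | 3,5-dibromoaniline | Nc1cc(Br)cc(Br)c1 | starting material
2 | N-(methoxymethyl)-3,5-dibromoaniline | COCNc1cc(Br)cc(Br)c1 | intermediate (not isolated)
3 | 3,5-dibromo-N-methylaniline | CNc1cc(Br)cc(Br)c1 | intermediate
4 | dibromoacetic acid | OC(=O)C(Br)Br | starting material
5 | dibromoacetic anhydride | O=C(OC(=O)C(Br)Br)C(Br)Br | intermediate (not isolated)
6 | 2,2-dibromo-N-(3,5-dibromophenyl)-N-methylacetamide | CN(C(=O)C(Br)Br)c1cc(Br)cc(Br)c1 | intermediate
7 | (±)-3,4,6-tribromo-1-methylindolin-2-one (racemic at C3) | CN1C(=O)C(Br)c2c(Br)cc(Br)cc21 | intermediate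
8 | 2,3,4,6-tetrabromo-1-methyl-1H-indole (achiral) | Cn1c(Br)c(Br)c2c(Br)cc(Br)cc21 | target

**Step count and risks**
Total steps: 4. Longest linear sequence: 4 (1 → 3 → 6 → 7 → 8).

Most likely to fail, in order:

1. Step 3 (ring closure of the gem-dibromide). The risks are that the benzylic C3–Br of 7 ionises a second time under AlBr3, that HBr reduces it, that bromine migrates on the ring, or that the doubly deactivated ring reacts too slowly. The fallback sets out from 3 and comes back to the route at 8; it no longer carries the C3 bromine through the C–C bond formation but installs it last by electrophilic substitution. 3 is acylated with bromoacetyl bromide (K2CO3, CH2Cl2, 0 °C) to give 2-bromo-N-(3,5-dibromophenyl)-N-methylacetamide F1. The ordinary Stollé cyclisation of this monobromide (AlBr3 melt, about 130 °C) gives 4,6-dibromo-1-methylindolin-2-one F2, which has no ionisable halogen at C3. POBr3 in refluxing 1,2-dichloroethane converts F2 into 2,4,6-tribromo-1-methyl-1H-indole F3, and NBS (1.05 equiv, THF, 0 °C) brominates the free C3 to give 8. This costs one extra step.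

2. Step 4 (POBr3 on a 3-bromooxindole). The risks are that 7 loses or exchanges its C3 bromide under hot HBr/POBr3, or dimerises, before the C2 oxygen is replaced. The fallback sets out from 7 and comes back at 8; it removes the C2 oxygen reductively and introduces the C2 bromine by electrophilic bromination instead. DIBAL-H (2.2 equiv, CH2Cl2, −78 → 0 °C) reduces the lactam to 3,4,6-tribromo-1-methylindolin-2-ol F4, which is not isolated and loses water on acidic work-up to give 3,4,6-tribromo-1-methyl-1H-indole F5. NBS (1.05 equiv, DMF, 0 °C → rt) then brominates C2 of this 3-bromoindole to give 8.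

3. Step 1 (mono-N-methylation). The risk is a mixture of unreacted 1, 3 and the N,N-dimethylaniline that is hard to separate and would carry through. The fallback sets out from 1 and comes back at 3; it replaces reductive alkylation by acylation and reduction, which cannot over-alkylate. 1 is heated with formic acid in toluene (Dean–Stark) to give N-(3,5-dibromophenyl)formamide F6, and BH3·SMe2 (THF, reflux; MeOH/HCl work-up) reduces the formamide to 3 without touching the aryl bromides.

**Further compounds**
F1 | step 3 | 2-bromo-N-(3,5-dibromophenyl)-N-methylacetamide | CN(C(=O)CBr)c1cc(Br)cc(Br)c1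
F2 | step 3 | 4,6-dibromo-1-methylindolin-2-one | CN1C(=O)Cc2c(Br)cc(Br)cc21
F3 | step 3 | 2,4,6-tribromo-1-methyl-1H-indole | Cn1c(Br)cc2c(Br)cc(Br)cc21
F4 | step 4 | 3,4,6-tribromo-1-methylindolin-2-ol | CN1C(O)C(Br)c2c(Br)cc(Br)cc21
F5 | step 4 | 3,4,6-tribromo-1-methyl-1H-indole | Cn1cc(Br)c2c(Br)cc(Br)cc21
F6 | step 1 | N-(3,5-dibromophenyl)formamide | O=CNc1cc(Br)cc(Br)c1
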